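**Retrosynthetic overview**

- Feature: the only ring is the 1,2-dioxane O1–O2–C3(OMe)–C4–C5–C6, with the acid arm C7–C8 on C6. The C3–OMe is cis to C7, so C3–C4–C5–C6–C7–C8 can be folded into a six-membered carbocycle by a temporary C3–C8 bond, with O1–O2 as its 1,4-bridge.
- Endgame: the enyne C(sp)–C(sp2) bond comes from Sonogashira coupling with (E)-1-iodoundec-1-ene, the alkyne carbon from an aldehyde (Ohira–Bestmann), and the free acid from its methyl ester.
- Excision of the tether: C3–OMe and the C8 carboxyl come from a bridged acyloxy peroxyketal, made by Baeyer–Villiger insertion into the C3–C8 bond of the C8 ketone.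
- Ring formation: the dioxane ring is closed by [4+2] addition of singlet oxygen across C3 and C6 of an (R)-cyclohexa-2,4-dienyl silyl ether, anti to the C8 silyloxy group, as a 2,3-dioxabicyclo[2.2.2]octene. The carbocycle is bought and is opened again in steps 13 and 14.
- Diene: from a commercial enone ketal by α-iodination, CBS reduction (sets C8), B-alkyl Suzuki coupling, ketal hydrolysis, dienyl triflate formation and reduction. This fixes the carbinol next to the substituted diene terminus without any regiochemical choice.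

Key step: step 9

Assumption: the acid is carried as its methyl ester, because the acidic methanol that installs the methoxy ketal should also esterify the liberated acid; the ester is hydrolysed in the last step.

**Route**

Step 1
Reactants: 1 1,4-dioxaspiro[4.5]dec-6-en-8-one
Product: 2 7-iodo-1,4-dioxaspiro[4.5]dec-6-en-8-one
Conditions: I2, pyridine, CH2Cl2, 0 °C to rt
Reagents that add atoms: iodine, II
Why: Johnson α-iodination of an enone (conjugate addition of pyridine, iodination of the enolate, elimination) should place iodine on the α-carbon C7 only.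

Step 2
Reactants: 2 7-iodo-1,4-dioxaspiro[4.5]dec-6-en-8-one
Product: 3 (8R)-7-iodo-1,4-dioxaspiro[4.5]dec-6-en-8-ol
Conditions: (S)-2-methyl-CBS-oxazaborolidine (0.2 equiv), BH3·SMe2, THF, 0 °C; MeOH quench
Reagents that add atoms: none
Why: Corey–Bakshi–Shibata reduction, in which the iodoalkenyl arm acts as the large substituent, so the (S)-catalyst should deliver hydride to the face that gives the 8R carbinol (catalyst control of the new stereocentre).

Step 3
Reactants: 4 but-3-en-1-ol
Product: 5 (but-3-en-1-yloxy)(tert-butyl)diphenylsilane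
Conditions: TBDPSCl, imidazole, CH2Cl2, rt
Reagents that add atoms: tert-butyl(chloro)diphenylsilane, CC(C)(C)[Si](Cl)(c1ccccc1)c1ccccc1
Why: Standard O-silylation of a primary alcohol gives an ether that survives every step up to step 15.

Step 4
Reactants: 5 (but-3-en-1-yloxy)(tert-butyl)diphenylsilane; 3 (8R)-7-iodo-1,4-dioxaspiro[4.5]dec-6-en-8-ol
Product: 7 (8R)-7-[4-(tert-butyldiphenylsilyloxy)butyl]-1,4-dioxaspiro[4.5]dec-6-en-8-ol, via B-alkyl-9-BBN borane 6 (not isolated)
Conditions: 5, 9-BBN, THF, rt; then 3, PdCl2(dppf), AsPh3, Cs2CO3, DMF/H2O, rt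
Reagents that add atoms: none
Why: Anti-Markovnikov hydroboration followed by B-alkyl Suzuki–Miyaura coupling at the vinyl C–I bond should attach the four-carbon arm to C7 without touching the free allylic alcohol or the C8 stereocentre.

Step 5
Reactants: 7 (8R)-7-[4-(tert-butyldiphenylsilyloxy)butyl]-1,4-dioxaspiro[4.5]dec-6-en-8-ol
Product: 8 (4R)-3-[4-(tert-butyldiphenylsilyloxy)butyl]-4-hydroxycyclohex-2-en-1-one
Conditions: PPTS, acetone/H2O, rt
Reagents that add atoms: water, O
Why: Acid-catalysed hydrolysis of the allylic ketal is fast because the oxocarbenium ion is conjugated, so mild acid should release the enone while the TBDPS ether and the carbinol stay intact.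

Step 6
Reactants: 8 (4R)-3-[4-(tert-butyldiphenylsilyloxy)butyl]-4-hydroxycyclohex-2-en-1-one
Product: 9 (4R)-3-[4-(tert-butyldiphenylsilyloxy)butyl]-4-(triethylsilyloxy)cyclohex-2-en-1-one
Conditions: TESCl, imidazole, DMAP (cat.), CH2Cl2, 0 °C
Reagents that add atoms: chlorotriethylsilane, CC[Si](Cl)(CC)CC
Why: O-silylation with a triethylsilyl group, chosen because it can later be removed in the presence of the primary TBDPS ether, which a hindered secondary TBS ether could not be.

Step 7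
Reactants: 9 (4R)-3-[4-(tert-butyldiphenylsilyloxy)butyl]-4-(triethylsilyloxy)cyclohex-2-en-1-one
Product: 11 (4R)-5-[4-(tert-butyldiphenylsilyloxy)butyl]-4-(triethylsilyloxy)cyclohexa-1,5-dien-1-yl trifluoromethanesulfonate, via lithium dienolate 10 (not isolated)
Conditions: LiN(iPr)2, THF, −78 °C; PhNTf2, −78 to 0 °C
Reagents that add atoms: N-phenylbis(trifluoromethanesulfonimide), O=S(=O)(N(c1ccccc1)S(=O)(=O)C(F)(F)F)C(F)(F)F
Why: Kinetic α′-deprotonation of the enone at C6 and O-triflation of the cross-conjugated dienolate should give the dienyl triflate, the γ-proton at the carbinol centre not being removed under kinetic conditions.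

Step 8
Reactants: 11 (4R)-5-[4-(tert-butyldiphenylsilyloxy)butyl]-4-(triethylsilyloxy)cyclohexa-1,5-dien-1-yl trifluoromethanesulfonate
Product: 12 (1R)-2-[4-(tert-butyldiphenylsilyloxy)butyl]cyclohexa-2,4-dien-1-yl triethylsilyl ether
Conditions: Pd(OAc)2, PPh3, Bu3N, HCO2H, DMF, 40 °C
Reagents that add atoms: none
Why: Palladium-catalysed formate reduction of an enol triflate (Cacchi-type hydrogenolysis) replaces OTf by H under buffered conditions, so the acid-sensitive dienyl silyl ether should not lose silanol and aromatise.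

Step 9
Reactants: 12 (1R)-2-[4-(tert-butyldiphenylsilyloxy)butyl]cyclohexa-2,4-dien-1-yl triethylsilyl ether
Product: 13 (1R,4R,7R)-1-[4-(tert-butyldiphenylsilyloxy)butyl]-7-(triethylsilyloxy)-2,3-dioxabicyclo[2.2.2]oct-5-ene
Conditions: O2, tetraphenylporphyrin (cat.), visible light, CH2Cl2, −78 °C
Reagents that add atoms: dioxygen, O=O
Why: Sensitised singlet oxygen adds to the ring-locked s-cis diene C3=C4–C5=C6 of 12 in a concerted suprafacial [4+2] cycloaddition that forms C3–O and C6–O in one event; the closest known reactions are the ascaridole-type photooxygenations of 1-alkylcyclohexa-1,3-dienes and the anti-selective additions to 5-oxygenated cyclohexa-1,3-dienes. The 1,2-dioxane ring of the target is closed by this cycloaddition as the peroxide bridge of a 2,3-dioxabicyclo[2.2.2]oct-5-ene, so no separate ring-closing substitution is involved. The two new stereocentres, C1 and C4 of 13 (C3 and C6 of the target), are created together and are tied to each other by the bicycle; their absolute sense is controlled by the C8 carbinol centre, whose triethylsilyloxy group should sit pseudoaxial next to the substituted diene terminus and block its own face, so that oxygen enters anti. The step needs π-facial selectivity, secured by that silyloxy group, and chemoselectivity for [4+2] over the ene reaction, secured by the s-cis geometry of the cyclohexadiene and the low temperature. A syn adduct would be a diastereomer and could be removed before C8 is oxidised, so it would cost material but not enantiopurity.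

Step 10
Reactants: 13 (1R,4R,7R)-1-[4-(tert-butyldiphenylsilyloxy)butyl]-7-(triethylsilyloxy)-2,3-dioxabicyclo[2.2.2]oct-5-ene
Product: 14 (1R,4S,6R)-1-[4-(tert-butyldiphenylsilyloxy)butyl]-6-(triethylsilyloxy)-2,3-dioxabicyclo[2.2.2]octane
Conditions: KO2C–N=N–CO2K, AcOH, CH2Cl2/MeOH, −20 °C to rt
Reagents that add atoms: none
Why: Diimide reduction transfers H2 to the strained bicyclic alkene by a concerted syn pathway and leaves the O–O bond untouched, which catalytic hydrogenation would not.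

Step 11
Reactants: 14 (1R,4S,6R)-1-[4-(tert-butyldiphenylsilyloxy)butyl]-6-(triethylsilyloxy)-2,3-dioxabicyclo[2.2.2]octane
Product: 15 (1R,4S,6R)-1-[4-(tert-butyldiphenylsilyloxy)butyl]-2,3-dioxabicyclo[2.2.2]octan-6-ol
Conditions: HF·pyridine, pyridine, THF, 0 °C
Reagents that add atoms: none
Why: Acidic fluoride desilylation should cleave the triethylsilyl ether far faster than the primary TBDPS ether, and the non-basic medium avoids Kornblum–DeLaMare cleavage at the bridgehead C–H.

Step 12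
Reactants: 15 (1R,4S,6R)-1-[4-(tert-butyldiphenylsilyloxy)butyl]-2,3-dioxabicyclo[2.2.2]octan-6-ol
Product: 16 (1S,4R)-4-[4-(tert-butyldiphenylsilyloxy)butyl]-2,3-dioxabicyclo[2.2.2]octan-5-one
Conditions: Dess–Martin periodinane, CH2Cl2, 0 °C to rt
Reagents that add atoms: none
Why: Dess–Martin oxidation works under neutral, base-free conditions, so the ketone should form without retro-oxa-Michael opening or base-induced peroxide cleavage.

Step 13
Reactants: 16 (1S,4R)-4-[4-(tert-butyldiphenylsilyloxy)butyl]-2,3-dioxabicyclo[2.2.2]octan-5-one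
Product: 17 (1R,5S)-1-[4-(tert-butyldiphenylsilyloxy)butyl]-2,6,7-trioxabicyclo[3.2.2]nonan-3-one
Conditions: mCPBA, NaHCO3, CH2Cl2, 0 °C to rt
Reagents that add atoms: 3-chloroperoxybenzoic acid, OOC(=O)c1cccc(Cl)c1
Why: Baeyer–Villiger oxidation, in which the tertiary, oxygen-substituted bridgehead carbon should migrate from the Criegee adduct in preference to CH2 and with retention, as in the oxidation of 7-oxabicyclo[2.2.1]heptan-2-ones to bridged acyloxy acetals.

Step 14
Reactants: 17 (1R,5S)-1-[4-(tert-butyldiphenylsilyloxy)butyl]-2,6,7-trioxabicyclo[3.2.2]nonan-3-one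
Product: 19 methyl 2-[(3S,6R)-6-[4-(tert-butyldiphenylsilyloxy)butyl]-6-methoxy-1,2-dioxan-3-yl]acetate, via methoxy acid 18 (not isolated)
Conditions: TsOH·H2O (0.2 equiv), MeOH, rt then 40 °C
Reagents that add atoms: methanol, CO
Why: Acid-catalysed ionisation of the acyloxy peroxyketal gives a peroxycarbenium ion that methanol captures, and Fischer esterification of the released acid follows; the ketal carbon should equilibrate to the isomer with axial OMe (anomeric effect) and equatorial chain, which is the cis isomer already present in the lactone.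

Step 15
Reactants: 19 methyl 2-[(3S,6R)-6-[4-(tert-butyldiphenylsilyloxy)butyl]-6-methoxy-1,2-dioxan-3-yl]acetate
Product: 20 methyl 2-[(3S,6R)-6-(4-hydroxybutyl)-6-methoxy-1,2-dioxan-3-yl]acetate
Conditions: TBAF, AcOH, THF, rt
Reagents that add atoms: none
Why: Fluoride desilylation buffered with acetic acid removes the TBDPS group without exposing the β-peroxy ester to free alkoxide.

Step 16
Reactants: 20 methyl 2-[(3S,6R)-6-(4-hydroxybutyl)-6-methoxy-1,2-dioxan-3-yl]acetate
Product: 21 methyl 2-[(3S,6R)-6-methoxy-6-(4-oxobutyl)-1,2-dioxan-3-yl]acetate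
Conditions: Dess–Martin periodinane, CH2Cl2, 0 °C to rt
Reagents that add atoms: none
Why: Dess–Martin oxidation of the primary alcohol stops at the aldehyde and is compatible with the dialkyl peroxide and the peroxyketal.

Step 17
Reactants: 21 methyl 2-[(3S,6R)-6-methoxy-6-(4-oxobutyl)-1,2-dioxan-3-yl]acetate
Product: 22 methyl 2-[(3S,6R)-6-methoxy-6-(pent-4-yn-1-yl)-1,2-dioxan-3-yl]acetate
Conditions: dimethyl (1-diazo-2-oxopropyl)phosphonate, K2CO3, MeOH, 0 °C to rt
Reagents that add atoms: dimethyl (1-diazo-2-oxopropyl)phosphonate, CC(=O)C(=[N+]=[N-])P(=O)(OC)OC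
Why: Ohira–Bestmann (Seyferth–Gilbert) homologation converts the aldehyde into the terminal alkyne with only carbonate in methanol as base, the mildest conditions for this one-carbon extension.

Step 18
Reactants: 23 undec-1-yne
Product: 25 (E)-1-iodoundec-1-ene, via alkenylzirconocene chloride 24 (not isolated)
Conditions: Cp2Zr(H)Cl, THF, rt; then I2, 0 °C
Reagents that add atoms: iodine, II
Why: Hydrozirconation adds Zr–H syn and anti-Markovnikov, and iodinolysis of the C–Zr bond proceeds with retention, so the E iodide should form.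

Step 19
Reactants: 22 methyl 2-[(3S,6R)-6-methoxy-6-(pent-4-yn-1-yl)-1,2-dioxan-3-yl]acetate; 25 (E)-1-iodoundec-1-ene
Product: 26 methyl 2-[(3S,6R)-6-[(E)-hexadec-6-en-4-yn-1-yl]-6-methoxy-1,2-dioxan-3-yl]acetate
Conditions: PdCl2(PPh3)2, CuI, iPr2NH, THF, rt, degassed
Reagents that add atoms: none
Why: Sonogashira coupling of a terminal alkyne with a vinyl iodide retains the E geometry and runs at room temperature, conditions under which 3-methoxy-1,2-dioxanes are known to survive palladium-mediated couplings.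

Step 20
Reactants: 26 methyl 2-[(3S,6R)-6-[(E)-hexadec-6-en-4-yn-1-yl]-6-methoxy-1,2-dioxan-3-yl]acetate
Product: 27 2-[(3S,6R)-6-[(E)-hexadec-6-en-4-yn-1-yl]-6-methoxy-1,2-dioxan-3-yl]acetic acid
Conditions: LiOH, THF/H2O, 0 °C; then aq. HCl to pH 4
Reagents that add atoms: lithium hydroxide, [Li+].[OH-]
Why: Saponification at the acyl carbon of the unhindered methyl ester should give the acid, the peroxyketal being stable to base and the stereocentres not being involved.

**Compound list**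

1 | 1,4-dioxaspiro[4.5]dec-6-en-8-one | O=C1C=CC2(CC1)OCCO2 | starting material
2 | 7-iodo-1,4-dioxaspiro[4.5]dec-6-en-8-one | O=C1CCC2(OCCO2)C=C1I | intermediate
3 | (8R)-7-iodo-1,4-dioxaspiro[4.5]dec-6-en-8-ol | O[C@@H]1CCC2(OCCO2)C=C1I | intermediate
4 | but-3-en-1-ol | C=CCCO | starting material
5 | (but-3-en-1-yloxy)(tert-butyl)diphenylsilane | C=CCCO[Si](c1ccccc1)(c1ccccc1)C(C)(C)C | intermediate
6 | 9-[4-(tert-butyldiphenylsilyloxy)butyl]-9-borabicyclo[3.3.1]nonane | CC(C)(C)[Si](c1ccccc1)(c1ccccc1)OCCCCB1C2CCCC1CCC2 | intermediate (not isolated)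
7 | (8R)-7-[4-(tert-butyldiphenylsilyloxy)butyl]-1,4-dioxaspiro[4.5]dec-6-en-8-ol | O[C@@H]1CCC2(OCCO2)C=C1CCCCO[Si](c1ccccc1)(c1ccccc1)C(C)(C)C | intermediate
8 | (4R)-3-[4-(tert-butyldiphenylsilyloxy)butyl]-4-hydroxycyclohex-2-en-1-one | O[C@@H]1CCC(=O)C=C1CCCCO[Si](c1ccccc1)(c1ccccc1)C(C)(C)C | intermediate
9 | (4R)-3-[4-(tert-butyldiphenylsilyloxy)butyl]-4-(triethylsilyloxy)cyclohex-2-en-1-one | CC[Si](CC)(CC)O[C@@H]1CCC(=O)C=C1CCCCO[Si](c1ccccc1)(c1ccccc1)C(C)(C)C | intermediate
10 | lithium (4R)-5-[4-(tert-butyldiphenylsilyloxy)butyl]-4-(triethylsilyloxy)cyclohexa-1,5-dien-1-olate | CC[Si](CC)(CC)O[C@@H]1CC=C(O[Li])C=C1CCCCO[Si](c1ccccc1)(c1ccccc1)C(C)(C)C | intermediate (not isolated)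
11 | (4R)-5-[4-(tert-butyldiphenylsilyloxy)butyl]-4-(triethylsilyloxy)cyclohexa-1,5-dien-1-yl trifluoromethanesulfonate | CC[Si](CC)(CC)O[C@@H]1CC=C(OS(=O)(=O)C(F)(F)F)C=C1CCCCO[Si](c1ccccc1)(c1ccccc1)C(C)(C)C | intermediate
12 | (1R)-2-[4-(tert-butyldiphenylsilyloxy)butyl]cyclohexa-2,4-dien-1-yl triethylsilyl ether | CC[Si](CC)(CC)O[C@@H]1CC=CC=C1CCCCO[Si](c1ccccc1)(c1ccccc1)C(C)(C)C | intermediate
13 | (1R,4R,7R)-1-[4-(tert-butyldiphenylsilyloxy)butyl]-7-(triethylsilyloxy)-2,3-dioxabicyclo[2.2.2]oct-5-ene | CC(C)(C)[Si](c1ccccc1)(c1ccccc1)OCCCC[C@@]12C=C[C@@H](C[C@H]1O[Si](CC)(CC)CC)OO2 | intermediate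
14 | (1R,4S,6R)-1-[4-(tert-butyldiphenylsilyloxy)butyl]-6-(triethylsilyloxy)-2,3-dioxabicyclo[2.2.2]octane | CC(C)(C)[Si](c1ccccc1)(c1ccccc1)OCCCC[C@@]12CC[C@@H](C[C@H]1O[Si](CC)(CC)CC)OO2 | intermediate
15 | (1R,4S,6R)-1-[4-(tert-butyldiphenylsilyloxy)butyl]-2,3-dioxabicyclo[2.2.2]octan-6-ol | CC(C)(C)[Si](c1ccccc1)(c1ccccc1)OCCCC[C@@]12CC[C@@H](C[C@H]1O)OO2 | intermediate
16 | (1S,4R)-4-[4-(tert-butyldiphenylsilyloxy)butyl]-2,3-dioxabicyclo[2.2.2]octan-5-one | CC(C)(C)[Si](c1ccccc1)(c1ccccc1)OCCCC[C@@]12CC[C@@H](CC1=O)OO2 | intermediate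
17 | (1R,5S)-1-[4-(tert-butyldiphenylsilyloxy)butyl]-2,6,7-trioxabicyclo[3.2.2]nonan-3-one | CC(C)(C)[Si](c1ccccc1)(c1ccccc1)OCCCC[C@@]12CC[C@@H](CC(=O)O1)OO2 | intermediate
18 | 2-[(3S,6R)-6-[4-(tert-butyldiphenylsilyloxy)butyl]-6-methoxy-1,2-dioxan-3-yl]acetic acid | CC(C)(C)[Si](c1ccccc1)(c1ccccc1)OCCCC[C@]1(OC)CC[C@@H](CC(=O)O)OO1 | intermediate (not isolated)
19 | methyl 2-[(3S,6R)-6-[4-(tert-butyldiphenylsilyloxy)butyl]-6-methoxy-1,2-dioxan-3-yl]acetate | CC(C)(C)[Si](c1ccccc1)(c1ccccc1)OCCCC[C@]1(OC)CC[C@@H](CC(=O)OC)OO1 | intermediate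
20 | methyl 2-[(3S,6R)-6-(4-hydroxybutyl)-6-methoxy-1,2-dioxan-3-yl]acetate | OCCCC[C@]1(OC)CC[C@@H](CC(=O)OC)OO1 | intermediate
21 | methyl 2-[(3S,6R)-6-methoxy-6-(4-oxobutyl)-1,2-dioxan-3-yl]acetate | O=CCCC[C@]1(OC)CC[C@@H](CC(=O)OC)OO1 | intermediate
22 | methyl 2-[(3S,6R)-6-methoxy-6-(pent-4-yn-1-yl)-1,2-dioxan-3-yl]acetate | C#CCCC[C@]1(OC)CC[C@@H](CC(=O)OC)OO1 | intermediate
23 | undec-1-yne | CCCCCCCCCC#C | starting material
24 | chlorobis(cyclopentadienyl)[(E)-undec-1-en-1-yl]zirconium | CCCCCCCCC/C=C/[Zr](Cl)(C1C=CC=C1)C1C=CC=C1 | intermediate (not isolated)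
25 | (E)-1-iodoundec-1-ene | CCCCCCCCC/C=C/I | intermediate
26 | methyl 2-[(3S,6R)-6-[(E)-hexadec-6-en-4-yn-1-yl]-6-methoxy-1,2-dioxan-3-yl]acetate | CCCCCCCCC/C=C/C#CCCC[C@]1(OC)CC[C@@H](CC(=O)OC)OO1 | intermediate
27 | 2-[(3S,6R)-6-[(E)-hexadec-6-en-4-yn-1-yl]-6-methoxy-1,2-dioxan-3-yl]acetic acid | CCCCCCCCC/C=C/C#CCCC[C@]1(OC)CC[C@@H](CC(=O)O)OO1 | target

**Step count**

Total: 20 steps. Longest linear sequence: 18 steps (steps 1, 2, 4 to 17, 19 and 20, from compound 1).

**Three steps most likely to fail**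

Step 9. Singlet oxygen may attack both faces of the diene if the silyloxy group shields too weakly, ene-type hydroperoxidation at the trisubstituted alkene may compete, and the dienyl ether may lose silanol and aromatise. The fallback sets out from 2 and comes back at 16; it replaces steric shielding by hydroxyl-directed delivery in the enantiomeric carbinol series.
- Reduction of 2 with the (R)-configured oxazaborolidine and BH3·SMe2 should give (8S)-7-iodo-1,4-dioxaspiro[4.5]dec-6-en-8-ol F1.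
- Coupling with borane 6 as in step 4 gives (8S)-7-[4-(tert-butyldiphenylsilyloxy)butyl]-1,4-dioxaspiro[4.5]dec-6-en-8-ol F2.
- Ketal hydrolysis gives (4S)-3-[4-(tert-butyldiphenylsilyloxy)butyl]-4-hydroxycyclohex-2-en-1-one F3, and silylation gives (4S)-3-[4-(tert-butyldiphenylsilyloxy)butyl]-4-(triethylsilyloxy)cyclohex-2-en-1-one F4.
- LiN(iPr)2 gives lithium (4S)-5-[4-(tert-butyldiphenylsilyloxy)butyl]-4-(triethylsilyloxy)cyclohexa-1,5-dien-1-olate F5, which PhNTf2 converts into (4S)-5-[4-(tert-butyldiphenylsilyloxy)butyl]-4-(triethylsilyloxy)cyclohexa-1,5-dien-1-yl trifluoromethanesulfonate F6.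
- Formate reduction as in step 8 gives (1S)-2-[4-(tert-butyldiphenylsilyloxy)butyl]cyclohexa-2,4-dien-1-yl triethylsilyl ether F7.
- Buffered fluoride (TBAF, AcOH, THF, 0 °C) removes the triethylsilyl group to give (1S)-2-[4-(tert-butyldiphenylsilyloxy)butyl]cyclohexa-2,4-dien-1-ol F8.
- Photooxygenation of the free dienol in a non-polar solvent (O2, tetraphenylporphyrin, light, CCl4, 0 °C) should be steered by hydrogen bonding of the allylic hydroxyl to the face syn to OH. In the S series this is the same face as anti attack on 12, so it should give (1R,4R,7S)-1-[4-(tert-butyldiphenylsilyloxy)butyl]-2,3-dioxabicyclo[2.2.2]oct-5-en-7-ol F9.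
- Diimide reduction gives (1R,4S,6S)-1-[4-(tert-butyldiphenylsilyloxy)butyl]-2,3-dioxabicyclo[2.2.2]octan-6-ol F10, the carbinol epimer of 15, and Dess–Martin oxidation of it gives ketone 16.

Step 13. The methylene carbon may migrate instead of the peroxy-substituted bridgehead, the α-peroxy ketone may fragment under the peracid, or the acylal product may be hydrolysed. The fallback sets out from 16 and comes back at 19; it cuts the C–C bond by Beckmann fragmentation instead of oxygen insertion.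
- Ketone 16 with NH2OH·HCl and NaOAc in MeOH gives (1S,4R)-4-[4-(tert-butyldiphenylsilyloxy)butyl]-2,3-dioxabicyclo[2.2.2]octan-5-one oxime F11.
- O-Sulfonylation (TsCl, pyridine, CH2Cl2, 0 °C) followed by addition of MeOH should break the bond between the oxime carbon and the peroxy-substituted bridgehead. Methanol captures the peroxy-stabilised cation to give 2-[(3S,6R)-6-[4-(tert-butyldiphenylsilyloxy)butyl]-6-methoxy-1,2-dioxan-3-yl]acetonitrile F12.
- Pinner methanolysis (HCl in MeOH, 0 °C, then water) passes through methyl 2-[(3S,6R)-6-[4-(tert-butyldiphenylsilyloxy)butyl]-6-methoxy-1,2-dioxan-3-yl]acetimidate hydrochloride F13. It converts the nitrile into the methyl ester and equilibrates the ketal carbon, returning ester 19.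

Step 19. Low-valent palladium with phosphine or the copper acetylide may reduce the O–O bond, the amine may trigger Kornblum–DeLaMare cleavage at the C–H next to the peroxide, and the alkyne may homocouple. The fallback sets out from 22 and 25 and comes back at 26; it reverses the polarity of the coupling and needs neither amine nor copper acetylide.
- Alkyne 22 is iodinated (N-iodosuccinimide, AgNO3 cat., acetone, rt) to methyl 2-[(3S,6R)-6-(5-iodopent-4-yn-1-yl)-6-methoxy-1,2-dioxan-3-yl]acetate F14.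
- Iodide 25 is converted by iodine–lithium exchange (t-BuLi, Et2O, −78 °C) and Bu3SnCl into (E)-tributyl(undec-1-en-1-yl)stannane F15.
- Stille coupling of F14 with F15 (PdCl2(MeCN)2, DMF, rt) gives 26.

**Further compounds**

F1 | step 9 | (8S)-7-iodo-1,4-dioxaspiro[4.5]dec-6-en-8-ol | O[C@H]1CCC2(OCCO2)C=C1I
F2 | step 9 | (8S)-7-[4-(tert-butyldiphenylsilyloxy)butyl]-1,4-dioxaspiro[4.5]dec-6-en-8-ol | O[C@H]1CCC2(OCCO2)C=C1CCCCO[Si](c1ccccc1)(c1ccccc1)C(C)(C)C
F3 | step 9 | (4S)-3-[4-(tert-butyldiphenylsilyloxy)butyl]-4-hydroxycyclohex-2-en-1-one | O[C@H]1CCC(=O)C=C1CCCCO[Si](c1ccccc1)(c1ccccc1)C(C)(C)C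
F4 | step 9 | (4S)-3-[4-(tert-butyldiphenylsilyloxy)butyl]-4-(triethylsilyloxy)cyclohex-2-en-1-one | CC[Si](CC)(CC)O[C@H]1CCC(=O)C=C1CCCCO[Si](c1ccccc1)(c1ccccc1)C(C)(C)C
F5 | step 9 | lithium (4S)-5-[4-(tert-butyldiphenylsilyloxy)butyl]-4-(triethylsilyloxy)cyclohexa-1,5-dien-1-olate | CC[Si](CC)(CC)O[C@H]1CC=C(O[Li])C=C1CCCCO[Si](c1ccccc1)(c1ccccc1)C(C)(C)C
F6 | step 9 | (4S)-5-[4-(tert-butyldiphenylsilyloxy)butyl]-4-(triethylsilyloxy)cyclohexa-1,5-dien-1-yl trifluoromethanesulfonate | CC[Si](CC)(CC)O[C@H]1CC=C(OS(=O)(=O)C(F)(F)F)C=C1CCCCO[Si](c1ccccc1)(c1ccccc1)C(C)(C)C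
F7 | step 9 | (1S)-2-[4-(tert-butyldiphenylsilyloxy)butyl]cyclohexa-2,4-dien-1-yl triethylsilyl ether | CC[Si](CC)(CC)O[C@H]1CC=CC=C1CCCCO[Si](c1ccccc1)(c1ccccc1)C(C)(C)C
F8 | step 9 | (1S)-2-[4-(tert-butyldiphenylsilyloxy)butyl]cyclohexa-2,4-dien-1-ol | O[C@H]1CC=CC=C1CCCCO[Si](c1ccccc1)(c1ccccc1)C(C)(C)C
F9 | step 9 | (1R,4R,7S)-1-[4-(tert-butyldiphenylsilyloxy)butyl]-2,3-dioxabicyclo[2.2.2]oct-5-en-7-ol | CC(C)(C)[Si](c1ccccc1)(c1ccccc1)OCCCC[C@@]12C=C[C@@H](C[C@@H]1O)OO2
F10 | step 9 | (1R,4S,6S)-1-[4-(tert-butyldiphenylsilyloxy)butyl]-2,3-dioxabicyclo[2.2.2]octan-6-ol | CC(C)(C)[Si](c1ccccc1)(c1ccccc1)OCCCC[C@@]12CC[C@@H](C[C@@H]1O)OO2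
F11 | step 13 | (1S,4R)-4-[4-(tert-butyldiphenylsilyloxy)butyl]-2,3-dioxabicyclo[2.2.2]octan-5-one oxime (C=N geometry not fixed) | CC(C)(C)[Si](c1ccccc1)(c1ccccc1)OCCCC[C@@]12CC[C@@H](CC1=NO)OO2
F12 | step 13 | 2-[(3S,6R)-6-[4-(tert-butyldiphenylsilyloxy)butyl]-6-methoxy-1,2-dioxan-3-yl]acetonitrile | CC(C)(C)[Si](c1ccccc1)(c1ccccc1)OCCCC[C@]1(OC)CC[C@@H](CC#N)OO1
F13 | step 13 | methyl 2-[(3S,6R)-6-[4-(tert-butyldiphenylsilyloxy)butyl]-6-methoxy-1,2-dioxan-3-yl]acetimidate hydrochloride | CC(C)(C)[Si](c1ccccc1)(c1ccccc1)OCCCC[C@]1(OC)CC[C@@H](CC(=N)OC)OO1.Cl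
F14 | step 19 | methyl 2-[(3S,6R)-6-(5-iodopent-4-yn-1-yl)-6-methoxy-1,2-dioxan-3-yl]acetate | IC#CCCC[C@]1(OC)CC[C@@H](CC(=O)OC)OO1
F15 | step 19 | (E)-tributyl(undec-1-en-1-yl)stannane | CCCCCCCCC/C=C/[Sn](CCCC)(CCCC)CCCC
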